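All runs were generated by integration with made-up constants, noise included.

Which flask ends with more target, delta at 80 h or eta at 50 h, and how much does each hold?

common to all: free catalyst 0.5 mol%
- east: starting material 0.13 M; reagent 0.60 equiv; run made earlier
- north-west: starting material 0.42 M; reagent 0.60 equiv; run made earlier
- delta: starting material 0.10 M; reagent 0.600 equiv; time 80 h
- eta: starting material 0.33 M; reagent 0.600 equiv; time 50 h

| run | time / h | target / % | starting material / % |
|---|---|---|---|
| east | 4.00 | 1.2 | 98.4 |
| east | 6.00 | 2.4 | 97.1 |
| east | 10.0 | 3.6 | 96.4 |
| east | 15.0 | 5.4 | 94.2 |
| east | 20.0 | 7.1 | 92.7 |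
| east | 30.0 | 9.6 | 89.4 |
| east | 48.0 | 14.6 | 84.1 |
| north-west | 8.00 | 6.8 | 92.8 |
| north-west | 15.0 | 12.1 | 86.4 |
| north-west | 20.0 | 15.6 | 82.9 |
| north-west | 30.0 | 21.4 | 75.4 |
| north-west | 40.0 | 25.9 | 69.3 |
| north-west | 48.0 | 29.1 | 64.9 |

(scatter of a reading: 0.3 percentage points)

1. the flask that ends with the higher amount of target, in percent of the starting material charged, or "neither" when 2 percentage points or less lies between them (delta / eta / neither)
2. final target, as a percentage of the starting material charged, in delta
3. final target, as a percentage of the starting material charged, in eta

- where the amount of starting material changes, what is given in equivalents or mol% on it follows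

I solve it at both ends and join. At the start, consumption climbs on a straight line. At the far end it levels off at the charge of the limiting reagent, 0.600 equiv, if each starting material takes one reagent, as I assume. I join the ends with a reagent clock, x = ln(reagent charged / reagent left) = k·t:

consumed = 0.600 × (1 − e^(−x))

My first way uses the starting-material column. Its last readings give k = 0.00641 h⁻¹ in east and 0.0183 h⁻¹ in north-west, so k grows as concentration to the power n = 0.895. Scaling from the nearer run:

delta: x = 0.406, consumed 20.0%
eta: x = 0.738, consumed 31.3%

This x is what I carry forward.

Part of what is consumed does not appear as target in the two runs. I take missing over target as proportional to concentration times time, with a = 0.0102 M⁻¹ h⁻¹ read from north-west, so target = consumed / (1 + a·c·t). That gives 18.5% in delta and 26.8% in eta.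

My second way runs the same clock on the target column. Its power is 0.739, and it gives 19.1% in delta and 26.4% in eta.

Both ways put eta ahead by more than the margin, but they part by 0.60 percentage points in delta, whose concentration lies below both runs, and by 0.40 points in eta. The missing share of what is consumed is larger in north-west, 17.1%, than in east, 8.18%. That loss flattens the target clock's power, so the target column is the one that cheats, and I keep the first way.

The forecast, holding that “the fall in rate roughly tracks remaining reagent”, names eta, with 19.2% in delta, above mine, and 26.5% in eta, below mine.

The flask gives eta, with 17.8% in delta and 26.7% in eta.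

    starting material + free catalyst → catalyst intermediate A (k = 1.20 M⁻¹ min⁻¹)
    reagent + catalyst intermediate A → catalyst intermediate B (k = 0.190 M⁻¹ min⁻¹)
    catalyst intermediate B → catalyst intermediate C (k = 0.220 min⁻¹)
    catalyst intermediate C → free catalyst + target (k = 0.280 min⁻¹)
    target + free catalyst ⇌ isomer of the product + free catalyst, rate k5*[free catalyst]*[target] forward; the back reaction follows from the equilibrium constant (K = 2.40, k = 0.940 M⁻¹ min⁻¹)

Take delta with 0.85 mol% of free catalyst in place of 0.5 mol%. I stretch its clock in proportion to the catalyst, so x = 0.690. By this reckoning 50.2% of the reagent is left, 29.9% of the starting material is consumed and the target comes to 27.6%. In that flask at 80.0 h, 51% of the charged reagent is still there, unbound, 69.8% of the starting material remains, and the target stands at 25.6%.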